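All runs are simulated for substances that don't exist, noise included.

If you read the protic impurity as a concentration, you will expect the run charged with more of it to show the higher percentage of quenched substrate.

| flask | starting material | protic impurity | remark | time |
|---|---|---|---|---|
| maple | 0.018 M | 3.6 mM | run made earlier |  |
| cedar | 0.027 M | 3.6 mM | run made earlier |  |
| larch | 0.036 M | 5.4 mM | run made earlier |  |
| flask | 0.036 M | 3.60 mM |  | 50 min |

- maple (time / min: target / %, isomer of the product / %, quenched substrate / %): 4.00: 4.6, 11.4, 18.4; 10.0: 12.4, 19.3, 19.1; 20.0: 21.7, 28.0, 20.8; 50.0: 31.8, 34.2, 19.9
- cedar (time / min: target / %, isomer of the product / %, quenched substrate / %): 4.00: 5.2, 12.3, 13.4; 10.0: 13.4, 21.6, 13.3; 20.0: 22.7, 28.8, 12.7; 50.0: 33.6, 37.5, 12.4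
- larch (time / min: target / %, isomer of the product / %, quenched substrate / %): 12.0: 15.3, 23.2, 16.2; 25.0: 25.8, 31.1, 14.6; 40.0: 32.0, 35.7, 14.5; 50.0: 33.1, 38.0, 15.3

(each reading ± 0.5 percentage points)



- amount of target in the flask at 50 min, in percent of the starting material charged
- amount of isomer of the product in the flask at 50 min, in percent of the starting material charged
- amount of quenched substrate in the flask at 50 min, in percent of the starting material charged
- amount of starting material in the flask at 50 min, in percent of the starting material charged

Yet the larch run, charged with 1.50 times the impurity of the maple run, shows a lower percentage of quenched substrate at 50.0 min, each taken of its own charge: 15.3 % against 19.9 %. Now reckon the impurity as a fraction of the charge. It is 20.0 % in maple and 15.0 % in larch, and that is what the readings show. In maple, quenched substrate already stands at 18.4 % by 4.00 min.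

So treat the quench as over at the start and reckon with what it leaves free. For the flask it takes 10.0 %, so its active fraction, the share of the charge the impurity leaves free, is 90.0 %. Divide target at 50.0 min by each run's active fraction and you read 39.8 % in maple and 38.9 % in larch. Scaling the larch figure, which has the flask's charge, I expect 35.0 % target.

The forecast reasons that “the impurity simply consumes an equal amount of starting material at once”. It gives 35.3 % target, a little above mine, with 39.3 % isomer of the product, 10 % quenched substrate and 15.4 % starting material.

The flask gives 35.0 % target, 39.1 % isomer of the product, 10.0 % quenched substrate and 15.9 % starting material.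

    starting material ⇌ target (K = 3.00, k = 0.00420 min⁻¹)
    target ⇌ isomer of the product (K = 1.10, k = 0.200 min⁻¹)
    isomer of the product ⇌ starting material (k = 0.0150 min⁻¹)
    starting material + protic impurity → quenched substrate (k = 65.0 L mol⁻¹ min⁻¹)

With starting material held at its charge, the protic impurity, limiting reagent of the quench, has a half-life of 0.296 min, far shorter than the 10.7 min relaxation half-life of isomer of the product and starting material, and in the flask at 5.00 min it is down to 0.00874 % of its own charge. A neighbouring flask, the same but with its impurity at 2.50 % of the charge, has an active fraction of 97.5 %; scaling this flask's target by 97.5 % over 90.0 % gives 37.9 %, and that neighbour holds 37.9 %.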